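Retrosynthesis: the aryl–CH2 bond is cut first (Mannich-base alkylation of an acylphloroglucinol), then in one event the ring bonds C1–C6 and C4–C5 of the dearomatized ring (two-carbon ring expansion), then the C2–acyl bond and the four-membered ring.
Enabling feature: ring carbons C1–C4 (ring ketone, acyl-bearing C2, enol carbon C3, quaternary C4) are a 2-acyl-3-alkoxycyclobut-2-enone held by a C1–C4 bond that is absent from the target; C5–C6 (enol carbon and CH2-bearing carbon) is a polarized ynol unit that a metal can insert into that strained acyl–C(sp3) bond.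
Forward: four-membered ring by ketene/ynol ether [2+2] (step 5), acylation (step 6), six-membered ring by nickel-catalysed alkyne insertion (step 8), hydrolysis (step 9), methylene bridge to the aromatic ring last (step 11).
Stereochemistry: the [2+2] step gives both C4 epimers of the cyclobutenone as menthyl diastereomers; the (4S) one is isolated by chromatography (the other is discarded at this early stage) and its C4 is carried into the six-membered ring with retention; the menthyl, tin, silyl and dimethylamino helpers are all gone by the end.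
Key step: step 8

Remark: the target is an enolized 2-acylcyclohexane-1,3,5-trione written as one tautomer; its precursors are drawn in the same tautomer, the amino compound of step 9 is really an inner salt, and the dearomatized ring is numbered C1 (ring C=O), C2 (butanoyl), C3, C4 (quaternary), C5, C6 (CH2 substituent) throughout.

Step 1
Reactants: 1 propanoic acid; 2 1-bromo-3-methylbut-2-ene (prenyl bromide)
Product: 4 rac-2,5-dimethylhex-4-enoic acid, via dilithium dianion of propanoic acid 3 (not isolated)
Conditions: LiN(iPr)2 (2.1 equiv), THF, 0 °C; then 2, 0 °C → rt; 1 M HCl work-up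
Reagents that add atoms: none
Why: α-Alkylation of a carboxylic acid dianion with an allylic bromide is standard, and the stereocentre formed is racemic on purpose because it becomes the sp2 carbon of a ketene in step 5.

Step 2
Reactants: 4 rac-2,5-dimethylhex-4-enoic acid
Product: 5 rac-2,5-dimethylhex-4-enoyl chloride
Conditions: (COCl)2, DMF (cat.), CH2Cl2, 0 °C → rt
Reagents that add atoms: oxalyl chloride, ClC(=O)C(=O)Cl
Why: Acid chloride formation with oxalyl chloride under Vilsmeier-type catalysis is mild and should leave the trisubstituted alkene untouched.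

Step 3
Reactants: 6 (1R,2S,5R)-(−)-menthol; 7 trichloroethene
Product: 9 (E)-1,2-dichlorovinyl (1R,2S,5R)-menthyl ether, via potassium mentholate 8 (not isolated)
Conditions: KH, THF, rt; then 7, −50 °C → rt
Reagents that add atoms: none
Why: Addition–elimination of a potassium alkoxide on trichloroethene is the established entry to dichloroenol ethers of chiral secondary alcohols (ynol ether precursors), and the menthyl stereocentres are not touched.

Step 4
Reactants: 9 (E)-1,2-dichlorovinyl (1R,2S,5R)-menthyl ether
Product: 11 tributyl{[(1R,2S,5R)-menthyloxy]ethynyl}stannane, via lithium (menthyloxy)acetylide 10 (not isolated)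
Conditions: n-BuLi (2.2 equiv), THF, −78 → −40 °C; then Bu3SnCl, −78 °C → rt
Reagents that add atoms: tributyltin chloride, CCCC[Sn](Cl)(CCCC)CCCC
Why: Two equivalents of n-BuLi turn the dichloroenol ether into the lithium alkoxyacetylide (dehydrochlorination, then chlorine–lithium exchange), which is stannylated on carbon so that tin holds the place of the later butanoyl group.

Step 5
Reactants: 5 rac-2,5-dimethylhex-4-enoyl chloride; 11 tributyl{[(1R,2S,5R)-menthyloxy]ethynyl}stannane
Product: 13 (4S)-3-[(1R,2S,5R)-menthyloxy]-4-methyl-4-(3-methylbut-2-en-1-yl)-2-(tributylstannyl)cyclobut-2-en-1-one, via methyl(prenyl)ketene 12 (not isolated)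
Conditions: Et3N, CH2Cl2, 40 °C, slow addition of 5; chromatography on silica separates 13 from its (4R) epimer
Reagents that add atoms: none
Why: Ketene–ynol ether [2+2] cycloaddition, in which the nucleophilic tin-bearing alkyne carbon attacks the ketene carbonyl carbon and so fixes the 2-stannyl-3-alkoxy pattern; C4 arises from the planar ketene without facial control, so both C4 epimers are expected in similar amounts, the menthyl group serves to make them separable diastereomers, and the (4S) epimer is kept (configuration to be assigned by X-ray analysis of a crystalline derivative) while the (4R) epimer is removed at this early, inexpensive stage.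

Step 6
Reactants: 13 (4S)-stannylcyclobutenone; 14 butanoyl chloride
Product: 15 (4S)-2-butanoyl-3-[(1R,2S,5R)-menthyloxy]-4-methyl-4-(3-methylbut-2-en-1-yl)cyclobut-2-en-1-one
Conditions: Pd2(dba)3 (2.5 mol %), tri(2-furyl)phosphine (10 mol %), CuI (10 mol %), THF, rt → 45 °C
Reagents that add atoms: none
Why: Stille acylation of an α-stannyl enone with an acid chloride (zerovalent palladium with copper iodide as co-catalyst) is precedented for stannylated cyclobutenediones, runs under neutral conditions that spare the prenyl group and the enol ether, and does not touch C4.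

Step 7
Reactants: 16 N,N-dimethylprop-2-yn-1-amine
Product: 19 N,N-dimethyl-3-[(triisopropylsilyl)oxy]prop-2-yn-1-amine, via lithium acetylide 17 (not isolated), via lithium ynolate 18 (not isolated)
Conditions: n-BuLi, THF, −78 °C; t-BuOOLi (from t-BuOOH and LiN(SiMe3)2), −78 → 0 °C; iPr3SiOTf, −78 °C → rt
Reagents that add atoms: tert-butyl hydroperoxide, CC(C)(C)OO; triisopropylsilyl trifluoromethanesulfonate, CC(C)[Si](OS(=O)(=O)C(F)(F)F)(C(C)C)C(C)C
Why: Oxygenation of a lithium acetylide by lithium tert-butyl peroxide gives the lithium ynolate, which the bulky silyl triflate traps on oxygen as an isolable siloxyalkyne, a known one-flask route from terminal alkynes.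

Step 8
Reactants: 15 (4S)-2-butanoylcyclobutenone; 19 N,N-dimethyl-3-[(triisopropylsilyl)oxy]prop-2-yn-1-amine
Product: 20 (4S)-2-butanoyl-6-[(dimethylamino)methyl]-3-[(1R,2S,5R)-menthyloxy]-4-methyl-4-(3-methylbut-2-en-1-yl)-5-[(triisopropylsilyl)oxy]cyclohexa-2,5-dien-1-one
Conditions: Ni(cod)2 (10 mol %), PPh3 (20 mol %), toluene, 0 °C → rt, slow addition of 19 (1.3 equiv)
Reagents that add atoms: none
Why: Proposed new method: zerovalent nickel should add oxidatively to the strained acyl–C(sp3) bond C1–C4 of 15 (C4 is the only sp3 carbon on the ring ketone) to give a five-membered acyl(alkyl) metallacycle of divalent nickel, alkyne 19 then inserts, and C–C reductive elimination from the resulting seven-membered nickelacycle closes the six-membered carbocycle, so that C1–C6 and C4–C5 are made and C1–C4 is broken in one catalytic cycle (a formal [4+2] two-carbon ring expansion, not a pericyclic closure). The closest known reaction types are the nickel-catalysed benzannulation of cyclobutenones with alkynes, which gives phenols when C4 bears hydrogen, and the nickel-catalysed insertion of alkynes into cyclobutanones; new here are the fully substituted C4, which blocks tautomerization and leaves the cross-conjugated dienone, and the silyl ynol ether as the alkyne. No stereocentre is made from a planar carbon: C4 stays tetrahedral and nickel-bound throughout, and since oxidative addition and reductive elimination at carbon both go with retention, C5 takes the place that C1 held, so the configuration of 15 is relayed unchanged to C4 of 20 and is that of the target. The step needs regioselective insertion, which the polarity match should secure: the acyl(oxa-allyl)nickel unit is an acyl cation/dienolate equivalent and the siloxyalkyne is nucleophilic at its amine-bearing β-carbon (which bonds to acyl C1) and electrophilic at its oxygen-bearing α-carbon (which bonds to C4), as in nickel-catalysed couplings of ynamides with carbonyl compounds. It also needs stereochemical fidelity, secured by working at or below room temperature, far below the temperature at which a cyclobutenone opens thermally to a free vinylketene (which would planarize C4 and lead by [2+2] addition to another connectivity), while slow addition of 19 limits alkyne oligomerization.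

Step 9
Reactants: 20 (4S)-dienone
Product: 21 (4R)-2-butanoyl-6-[(dimethylamino)methyl]-3,5-dihydroxy-4-methyl-4-(3-methylbut-2-en-1-yl)cyclohexa-2,5-dien-1-one
Conditions: AcOH–THF–H2O (3:1:1), rt → 40 °C; concentrate below 30 °C
Reagents that add atoms: water, O
Why: Mild aqueous acid cleaves the silyl enol ether and, by addition–elimination of water at C3, the doubly activated menthyl enol ether of the 2-acyl-1,3-dione, while the amine is protonated, the prenyl alkene tolerates acetic acid, and C4 keeps its bonds (the descriptor changes from 4S to 4R only because silicon is lost).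

Step 10
Reactants: 22 5-methoxybenzene-1,3-diol; 23 butanenitrile
Product: 25 1-(2,4-dihydroxy-6-methoxyphenyl)butan-1-one, via ketiminium chloride 24 (not isolated)
Conditions: ZnCl2 (cat.), HCl (g), Et2O, 0 °C; then H2O, 100 °C
Reagents that add atoms: water, O
Why: Houben–Hoesch acylation of the phloroglucinol monomethyl ether, in which the nitrilium electrophile should attack para to a hydroxyl (the carbon between OH and OMe) and hydrolysis of the ketiminium salt gives the ketone, the minor 2,6-dihydroxy-4-methoxy isomer being removed by crystallization.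

Step 11
Reactants: 21 (4R)-Mannich base; 25 1-(2,4-dihydroxy-6-methoxyphenyl)butan-1-one
Product: 27 (4R)-2-butanoyl-6-[(3-butanoyl-2,6-dihydroxy-4-methoxyphenyl)methyl]-3,5-dihydroxy-4-methyl-4-(3-methylbut-2-en-1-yl)cyclohexa-2,5-dien-1-one (CNP0285707.1), via exocyclic enone 26 (not isolated)
Conditions: 25 (1.5 equiv), 1,4-dioxane, 80 °C
Reagents that add atoms: none
Why: Mannich-base alkylation, in which thermal loss of dimethylamine from the inner salt gives the exocyclic enone 26 (a quinone-methide equivalent) that is trapped by the phenoxide of 25 at the ring carbon between its two hydroxyls (the usual site of base-mediated C-alkylation of 2,4-dihydroxyacylphenones), which is the standard way to build the methylene bridge of dimeric acylphloroglucinols and does not involve C4.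

Compound list
1 | propanoic acid | CCC(=O)O | starting material
2 | 1-bromo-3-methylbut-2-ene (prenyl bromide) | CC(C)=CCBr | starting material
3 | dilithium dianion of propanoic acid (dilithium prop-1-ene-1,1-diolate) | CC=C([O-])[O-].[Li+].[Li+] | intermediate (not isolated)
4 | rac-2,5-dimethylhex-4-enoic acid | CC(C)=CCC(C)C(=O)O | intermediate
5 | rac-2,5-dimethylhex-4-enoyl chloride | CC(C)=CCC(C)C(=O)Cl | intermediate
6 | (1R,2S,5R)-(−)-menthol | O[C@@H]1C[C@H](C)CC[C@H]1C(C)C | starting material
7 | trichloroethene | ClC=C(Cl)Cl | starting material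
8 | potassium (1R,2S,5R)-mentholate | [K+].[O-][C@@H]1C[C@H](C)CC[C@H]1C(C)C | intermediate (not isolated)
9 | (E)-1,2-dichlorovinyl (1R,2S,5R)-menthyl ether | Cl/C=C(/Cl)O[C@@H]1C[C@H](C)CC[C@H]1C(C)C | intermediate
10 | lithium [(1R,2S,5R)-menthyloxy]acetylide | [Li+].[C-]#CO[C@@H]1C[C@H](C)CC[C@H]1C(C)C | intermediate (not isolated)
11 | tributyl{[(1R,2S,5R)-menthyloxy]ethynyl}stannane | CCCC[Sn](CCCC)(CCCC)C#CO[C@@H]1C[C@H](C)CC[C@H]1C(C)C | intermediate
12 | methyl(prenyl)ketene (2,5-dimethylhexa-1,4-dien-1-one) | CC(C)=CCC(C)=C=O | intermediate (not isolated)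
13 | (4S)-3-[(1R,2S,5R)-menthyloxy]-4-methyl-4-(3-methylbut-2-en-1-yl)-2-(tributylstannyl)cyclobut-2-en-1-one | CCCC[Sn](CCCC)(CCCC)C1=C(O[C@@H]2C[C@H](C)CC[C@H]2C(C)C)[C@](C)(CC=C(C)C)C1=O | intermediate
14 | butanoyl chloride | CCCC(=O)Cl | starting material
15 | (4S)-2-butanoyl-3-[(1R,2S,5R)-menthyloxy]-4-methyl-4-(3-methylbut-2-en-1-yl)cyclobut-2-en-1-one | CCCC(=O)C1=C(O[C@@H]2C[C@H](C)CC[C@H]2C(C)C)[C@](C)(CC=C(C)C)C1=O | intermediate
16 | N,N-dimethylprop-2-yn-1-amine | CN(C)CC#C | starting material
17 | lithium 3-(dimethylamino)prop-1-yn-1-ide (lithium acetylide) | [Li+].[C-]#CCN(C)C | intermediate (not isolated)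
18 | lithium 3-(dimethylamino)prop-1-yn-1-olate (lithium ynolate) | [Li+].[O-]C#CCN(C)C | intermediate (not isolated)
19 | N,N-dimethyl-3-[(triisopropylsilyl)oxy]prop-2-yn-1-amine | CN(C)CC#CO[Si](C(C)C)(C(C)C)C(C)C | intermediate
20 | (4S)-2-butanoyl-6-[(dimethylamino)methyl]-3-[(1R,2S,5R)-menthyloxy]-4-methyl-4-(3-methylbut-2-en-1-yl)-5-[(triisopropylsilyl)oxy]cyclohexa-2,5-dien-1-one | CCCC(=O)C1=C(O[C@@H]2C[C@H](C)CC[C@H]2C(C)C)[C@](C)(CC=C(C)C)C(O[Si](C(C)C)(C(C)C)C(C)C)=C(CN(C)C)C1=O | intermediate
21 | (4R)-2-butanoyl-6-[(dimethylamino)methyl]-3,5-dihydroxy-4-methyl-4-(3-methylbut-2-en-1-yl)cyclohexa-2,5-dien-1-one (Mannich base, inner salt) | CCCC(=O)C1=C(O)[C@](C)(CC=C(C)C)C(O)=C(CN(C)C)C1=O | intermediate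
22 | 5-methoxybenzene-1,3-diol | COc1cc(O)cc(O)c1 | starting material
23 | butanenitrile | CCCC#N | starting material
24 | 1-(2,4-dihydroxy-6-methoxyphenyl)butan-1-iminium chloride (ketiminium chloride) | CCCC(=[NH2+])c1c(O)cc(O)cc1OC.[Cl-] | intermediate (not isolated)
25 | 1-(2,4-dihydroxy-6-methoxyphenyl)butan-1-one | CCCC(=O)c1c(O)cc(O)cc1OC | intermediate
26 | (4S)-2-butanoyl-3-hydroxy-4-methyl-4-(3-methylbut-2-en-1-yl)-6-methylidenecyclohex-2-ene-1,5-dione (exocyclic enone; same spatial arrangement at C4 as 21) | CCCC(=O)C1=C(O)[C@](C)(CC=C(C)C)C(=O)C(=C)C1=O | intermediate (not isolated)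
27 | (4R)-2-butanoyl-6-[(3-butanoyl-2,6-dihydroxy-4-methoxyphenyl)methyl]-3,5-dihydroxy-4-methyl-4-(3-methylbut-2-en-1-yl)cyclohexa-2,5-dien-1-one (CNP0285707.1) | CCCC(=O)C1=C(O)[C@](C)(CC=C(C)C)C(O)=C(Cc2c(O)cc(OC)c(C(=O)CCC)c2O)C1=O | target

Total step count: 11. Longest linear sequence: 7 steps (3, 4, 5, 6, 8, 9, 11; equally 1, 2, 5, 6, 8, 9, 11).

Steps most likely to fail

Step 8 (Proposed new method). The metallacycle may release a free vinylketene, which planarizes C4 and erodes the stereochemical relay. The alkyne may also insert in the opposite sense, or simply oligomerize on nickel. The fallback uses known chemistry, sets out from 14 and 2 and comes back at 21. Friedel–Crafts acylation of commercial 2-methylbenzene-1,3,5-triol with 14 (AlCl3, nitrobenzene, 60 °C) should give 1-(2,4,6-trihydroxy-3-methylphenyl)butan-1-one F1. Alkylative dearomatization of F1 with 2 (NaOMe, MeOH, 0 °C) at the methyl-bearing carbon gives rac-2-butanoyl-3,5-dihydroxy-4-methyl-4-(3-methylbut-2-en-1-yl)cyclohexa-2,5-dien-1-one F2, which is separated from the aromatic C-prenyl isomer. A Mannich reaction at the one free ring CH with N,N-dimethylmethyleneiminium iodide (Et3N, CH2Cl2) gives rac-2-butanoyl-6-[(dimethylamino)methyl]-3,5-dihydroxy-4-methyl-4-(3-methylbut-2-en-1-yl)cyclohexa-2,5-dien-1-one F3. Preparative HPLC on a chiral stationary phase then delivers 21, and step 11 follows unchanged.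

Step 5. The hindered dialkylketene may add slowly while the alkynylstannane is protodestannylated, and above all the two C4 epimers may not separate on silica because the menthyl stereocentres are remote from C4. The fallback replaces early diastereomer separation by late enantiomer separation; it sets out from 5 and 11 and comes back at 21. Step 5 is run as described but the crude product is not separated, so that 13 is carried on together with its C4 epimer, (4R)-3-[(1R,2S,5R)-menthyloxy]-4-methyl-4-(3-methylbut-2-en-1-yl)-2-(tributylstannyl)cyclobut-2-en-1-one F4. The mixture is taken through steps 6, 8 and 9 under the same conditions. F4 then gives in turn (4R)-2-butanoyl-3-[(1R,2S,5R)-menthyloxy]-4-methyl-4-(3-methylbut-2-en-1-yl)cyclobut-2-en-1-one F5, then (4R)-2-butanoyl-6-[(dimethylamino)methyl]-3-[(1R,2S,5R)-menthyloxy]-4-methyl-4-(3-methylbut-2-en-1-yl)-5-[(triisopropylsilyl)oxy]cyclohexa-2,5-dien-1-one F6. Once the menthyl and silyl groups are hydrolysed, F6 gives (4S)-2-butanoyl-6-[(dimethylamino)methyl]-3,5-dihydroxy-4-methyl-4-(3-methylbut-2-en-1-yl)cyclohexa-2,5-dien-1-one F7, the enantiomer of 21. The pair is resolved by preparative HPLC on a chiral stationary phase, which delivers 21.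

Step 6. Transmetalation at the hindered, electron-rich α-stannyl enone may be slow, so that protodestannylation or decarbonylation of the acylpalladium takes over. The fallback builds the acyl group from carbon monoxide; it sets out from 13 and comes back at 15. Iododestannylation (I2, CH2Cl2, 0 °C) gives (4S)-2-iodo-3-[(1R,2S,5R)-menthyloxy]-4-methyl-4-(3-methylbut-2-en-1-yl)cyclobut-2-en-1-one F8. Carbonylative Negishi coupling of F8 (CO 1 atm, n-PrZnBr, Pd(PPh3)4, THF, rt) should then give 15.

Further compounds
F1 | step 8 | 1-(2,4,6-trihydroxy-3-methylphenyl)butan-1-one | CCCC(=O)c1c(O)cc(O)c(C)c1O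
F2 | step 8 | rac-2-butanoyl-3,5-dihydroxy-4-methyl-4-(3-methylbut-2-en-1-yl)cyclohexa-2,5-dien-1-one | CCCC(=O)C1=C(O)C(C)(CC=C(C)C)C(O)=CC1=O
F3 | step 8 | rac-2-butanoyl-6-[(dimethylamino)methyl]-3,5-dihydroxy-4-methyl-4-(3-methylbut-2-en-1-yl)cyclohexa-2,5-dien-1-one | CCCC(=O)C1=C(O)C(C)(CC=C(C)C)C(O)=C(CN(C)C)C1=O
F4 | step 5 | (4R)-3-[(1R,2S,5R)-menthyloxy]-4-methyl-4-(3-methylbut-2-en-1-yl)-2-(tributylstannyl)cyclobut-2-en-1-one | CCCC[Sn](CCCC)(CCCC)C1=C(O[C@@H]2C[C@H](C)CC[C@H]2C(C)C)[C@@](C)(CC=C(C)C)C1=O
F5 | step 5 | (4R)-2-butanoyl-3-[(1R,2S,5R)-menthyloxy]-4-methyl-4-(3-methylbut-2-en-1-yl)cyclobut-2-en-1-one | CCCC(=O)C1=C(O[C@@H]2C[C@H](C)CC[C@H]2C(C)C)[C@@](C)(CC=C(C)C)C1=O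
F6 | step 5 | (4R)-2-butanoyl-6-[(dimethylamino)methyl]-3-[(1R,2S,5R)-menthyloxy]-4-methyl-4-(3-methylbut-2-en-1-yl)-5-[(triisopropylsilyl)oxy]cyclohexa-2,5-dien-1-one | CCCC(=O)C1=C(O[C@@H]2C[C@H](C)CC[C@H]2C(C)C)[C@@](C)(CC=C(C)C)C(O[Si](C(C)C)(C(C)C)C(C)C)=C(CN(C)C)C1=O
F7 | step 5 | (4S)-2-butanoyl-6-[(dimethylamino)methyl]-3,5-dihydroxy-4-methyl-4-(3-methylbut-2-en-1-yl)cyclohexa-2,5-dien-1-one | CCCC(=O)C1=C(O)[C@@](C)(CC=C(C)C)C(O)=C(CN(C)C)C1=O
F8 | step 6 | (4S)-2-iodo-3-[(1R,2S,5R)-menthyloxy]-4-methyl-4-(3-methylbut-2-en-1-yl)cyclobut-2-en-1-one | IC1=C(O[C@@H]2C[C@H](C)CC[C@H]2C(C)C)[C@](C)(CC=C(C)C)C1=O
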